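**Retrosynthetic overview**
1. C14 ketone ⇐ oxidation of a C14 geminal bis(boronate); C13–C14 bond ⇐ SN2 alkylation of an α,α-diboryl carbanion (from the geminal bis(boronate) made by double hydroboration of 3-methylbut-1-yne) with a C13 allylic bromide.
2. C13 bromide ⇐ (E)-selective SeO2 allylic oxidation of the terminal methyl group, then chemoselective bromination of the primary allylic alcohol.
3. C1–furyl bond and the (S)-carbinol ⇐ enantiotopic-group-selective Suzuki coupling that desymmetrises an achiral geminal bis(boronate) with 3-bromofuran, then stereoretentive C–B oxidation (key step).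
4. C1–C2 bond ⇐ alkylation of lithiated bis(pinacolboryl)methane with (2E,6E)-farnesyl bromide, which brings all three E-trisubstituted alkenes.
5. No ring is formed; the furan ring enters intact.

Atom numbers used below: C1 = carbinol carbon, C13 = allylic CH2 next to the ketone, C14 = ketone carbon. Bpin = 4,4,5,5-tetramethyl-1,3,2-dioxaborolan-2-yl.

Whichever enantiomer of the TADDOL-derived phosphoramidite ligand gives the (S)-configured secondary boronate is used in step 2.

**Step 1**
Reactants: 1 bis[(pinacolato)boryl]methane; 2 (2E,6E)-farnesyl bromide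
Product: 4 2,2'-[(3E,7E)-4,8,12-trimethyltrideca-3,7,11-triene-1,1-diyl]bis(4,4,5,5-tetramethyl-1,3,2-dioxaborolane), via [bis(pinacolboryl)methyl]lithium 3 (not isolated)
Conditions: lithium 2,2,6,6-tetramethylpiperidide (1.05 equiv), THF, 0 °C, 10 min; then 2, 0 °C → rt
Reagents that add atoms: none
Why: The α,α-diboryl carbanion (stabilised by two vacant boron p orbitals) is alkylated in an SN2 reaction at the primary allylic carbon of 2, so both alkene geometries are untouched and no stereocentre is formed.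

**Step 2**
Reactants: 4 the geminal bis(boronate); 5 3-bromofuran
Product: 7 (1S,3E,7E)-1-(furan-3-yl)-4,8,12-trimethyltrideca-3,7,11-trien-1-ol, via the (S)-secondary pinacol boronate 6 (not isolated)
Conditions: Pd(OAc)2 (5 mol %), TADDOL-derived P–NMe2 phosphoramidite ligand (10 mol %, the enantiomer that gives 6), KOH (8 M aq), 1,4-dioxane, rt → 40 °C; then 30% aq H2O2, THF, 0 °C → rt
Reagents that add atoms: hydrogen peroxide, OO
Why: Enantiotopic-group-selective Suzuki–Miyaura cross-coupling (the key, symmetry-breaking step): hydroxide activates the geminal bis(boronate), the chiral ligand on (3-furyl)Pd(OH)L (divalent palladium) decides which of the two enantiotopic boryl groups of achiral 4 transmetalates, reductive elimination forges the C1–furyl bond and sets C1 as S (er about 95:5 is typical for this reaction class, upgraded on 7 by preparative chiral HPLC if needed), and the in-flask peroxide oxidation replaces boron by hydroxyl with retention.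

**Step 3**
Reactants: 7 the (S)-furyl carbinol
Product: 8 (1S,3E,7E,11E)-1-(furan-3-yl)-4,8,12-trimethyltrideca-3,7,11-triene-1,13-diol
Conditions: SeO2 (0.3 equiv), tert-butyl hydroperoxide (70% aq, 3 equiv), salicylic acid (0.1 equiv), CH2Cl2, 0 °C → rt, stopped at partial conversion
Reagents that add atoms: tert-butyl hydroperoxide, CC(C)(C)OO (terminal oxidant); selenium dioxide, O=[Se]=O (oxygen carrier)
Why: SeO2-catalysed allylic oxidation (ene reaction, then [2,3]-sigmatropic shift) attacks the most electron-rich and least hindered terminal trisubstituted alkene and hydroxylates its (E)-methyl group selectively, the established pattern for farnesyl termini, and the mild catalytic conditions should leave the 3-alkylfuran and the secondary alcohol intact.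

**Step 4**
Reactants: 8 the diol
Product: 9 (1S,3E,7E,11E)-13-bromo-1-(furan-3-yl)-4,8,12-trimethyltrideca-3,7,11-trien-1-ol
Conditions: CBr4 (1.1 equiv), PPh3 (1.15 equiv), CH2Cl2, −30 °C, 30 min
Reagents that add atoms: carbon tetrabromide, BrC(Br)(Br)Br
Why: Appel reaction: at −30 °C the alkoxyphosphonium salt forms far faster at the unhindered primary allylic hydroxyl than at the secondary carbinol, and SN2 displacement by bromide gives the primary allylic bromide without allylic shift or change at C1.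

**Step 5**
Reactants: 10 3-methylbut-1-yne; 11 pinacolborane (4,4,5,5-tetramethyl-1,3,2-dioxaborolane)
Product: 13 2,2'-(3-methylbutane-1,1-diyl)bis(4,4,5,5-tetramethyl-1,3,2-dioxaborolane), via (E)-alkenyl pinacol boronate 12 (not isolated)
Conditions: [RhCl(C8H12)]2 (2.5 mol %; C8H12 = 1,5-cyclooctadiene), 1,4-bis(diphenylphosphino)butane (5 mol %), 11 (2.3 equiv), 1,2-dichloroethane, sealed tube, 0 °C → rt, 12 h
Reagents that add atoms: none
Why: Rhodium-catalysed sequential double hydroboration of a terminal alkyne (monovalent rhodium catalyst): syn anti-Markovnikov H–B addition gives the (E)-alkenyl boronate 12, and the second H–B addition places boron on the carbon that already bears boron (α-boryl stabilisation of the alkylrhodium intermediate, while the isopropyl group shields the other carbon), so the 1,1-bis(boronate) forms without a stereocentre.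

**Step 6**
Reactants: 9 the bromo alcohol; 13 the isobutyl geminal bis(boronate)
Product: 16 (1S,3E,7E,11E)-1-(furan-3-yl)-4,8,12,16-tetramethyl-14,14-bis(4,4,5,5-tetramethyl-1,3,2-dioxaborolan-2-yl)heptadeca-3,7,11-trien-1-ol, via lithiated bis(boronate) 14 (not isolated), via lithium alkoxide 15 (not isolated)
Conditions: 13 (2.3 equiv), lithium 2,2,6,6-tetramethylpiperidide (2.2 equiv), THF, 0 °C, 30 min; then 9, −78 → 0 °C; water work-up
Reagents that add atoms: none
Why: Deprotonative alkylation of a geminal bis(boronate): the first equivalent of carbanion 14 only removes the hydroxyl proton (giving alkoxide 15 and returning 13), the second displaces the primary allylic bromide in an SN2 reaction at the unhindered CH2 end, so the 11E alkene and the C1 stereocentre are unchanged.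

**Step 7**
Reactants: 16 the C14 geminal bis(boronate)
Product: 17 (6E,10E,14E,17S)-17-(furan-3-yl)-17-hydroxy-2,6,10,14-tetramethylheptadeca-6,10,14-trien-4-one (target)
Conditions: 30% aq H2O2, aq NaHCO3 buffer (pH about 8), THF, 0 °C → rt
Reagents that add atoms: hydrogen peroxide, OO
Why: Oxidative C–B cleavage (two 1,2-shifts from boron to oxygen) turns the C(Bpin)2 carbon into a gem-diol derivative that collapses to the ketone, while the near-neutral buffer keeps the β,γ-unsaturated ketone from moving into conjugation and leaves furan, alkenes and carbinol untouched.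

**Compound list**
1 | bis[(pinacolato)boryl]methane, 2,2'-methylenebis(4,4,5,5-tetramethyl-1,3,2-dioxaborolane) | C(B1OC(C)(C)C(C)(C)O1)B1OC(C)(C)C(C)(C)O1 | starting material
2 | (2E,6E)-farnesyl bromide, (2E,6E)-1-bromo-3,7,11-trimethyldodeca-2,6,10-triene | CC(C)=CCC/C(C)=C/CC/C(C)=C/CBr | starting material
3 | [bis(4,4,5,5-tetramethyl-1,3,2-dioxaborolan-2-yl)methyl]lithium (formed in the flask) | [Li]C(B1OC(C)(C)C(C)(C)O1)B1OC(C)(C)C(C)(C)O1 | intermediate
4 | 2,2'-[(3E,7E)-4,8,12-trimethyltrideca-3,7,11-triene-1,1-diyl]bis(4,4,5,5-tetramethyl-1,3,2-dioxaborolane) | CC(C)=CCC/C(C)=C/CC/C(C)=C/CC(B1OC(C)(C)C(C)(C)O1)B1OC(C)(C)C(C)(C)O1 | intermediate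
5 | 3-bromofuran | Brc1ccoc1 | starting material
6 | 2-[(1S,3E,7E)-1-(furan-3-yl)-4,8,12-trimethyltrideca-3,7,11-trien-1-yl]-4,4,5,5-tetramethyl-1,3,2-dioxaborolane (formed in the flask) | CC(C)=CCC/C(C)=C/CC/C(C)=C/C[C@H](B1OC(C)(C)C(C)(C)O1)c1ccoc1 | intermediate
7 | (1S,3E,7E)-1-(furan-3-yl)-4,8,12-trimethyltrideca-3,7,11-trien-1-ol | CC(C)=CCC/C(C)=C/CC/C(C)=C/C[C@H](O)c1ccoc1 | intermediate
8 | (1S,3E,7E,11E)-1-(furan-3-yl)-4,8,12-trimethyltrideca-3,7,11-triene-1,13-diol | OC/C(C)=C/CC/C(C)=C/CC/C(C)=C/C[C@H](O)c1ccoc1 | intermediate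
9 | (1S,3E,7E,11E)-13-bromo-1-(furan-3-yl)-4,8,12-trimethyltrideca-3,7,11-trien-1-ol | BrC/C(C)=C/CC/C(C)=C/CC/C(C)=C/C[C@H](O)c1ccoc1 | intermediate
10 | 3-methylbut-1-yne (isopropylacetylene) | CC(C)C#C | starting material
11 | pinacolborane, 4,4,5,5-tetramethyl-1,3,2-dioxaborolane | B1OC(C)(C)C(C)(C)O1 | starting material
12 | 4,4,5,5-tetramethyl-2-[(1E)-3-methylbut-1-en-1-yl]-1,3,2-dioxaborolane (formed in the flask) | CC(C)/C=C/B1OC(C)(C)C(C)(C)O1 | intermediate
13 | 2,2'-(3-methylbutane-1,1-diyl)bis(4,4,5,5-tetramethyl-1,3,2-dioxaborolane) | CC(C)CC(B1OC(C)(C)C(C)(C)O1)B1OC(C)(C)C(C)(C)O1 | intermediate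
14 | [3-methyl-1,1-bis(4,4,5,5-tetramethyl-1,3,2-dioxaborolan-2-yl)butyl]lithium (formed in the flask) | [Li]C(CC(C)C)(B1OC(C)(C)C(C)(C)O1)B1OC(C)(C)C(C)(C)O1 | intermediate
15 | lithium (1S,3E,7E,11E)-13-bromo-1-(furan-3-yl)-4,8,12-trimethyltrideca-3,7,11-trien-1-olate (formed in the flask) | BrC/C(C)=C/CC/C(C)=C/CC/C(C)=C/C[C@H]([O-])c1ccoc1.[Li+] | intermediate
16 | (1S,3E,7E,11E)-1-(furan-3-yl)-4,8,12,16-tetramethyl-14,14-bis(4,4,5,5-tetramethyl-1,3,2-dioxaborolan-2-yl)heptadeca-3,7,11-trien-1-ol | CC(C)CC(C/C(C)=C/CC/C(C)=C/CC/C(C)=C/C[C@H](O)c1ccoc1)(B1OC(C)(C)C(C)(C)O1)B1OC(C)(C)C(C)(C)O1 | intermediate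
17 | (6E,10E,14E,17S)-17-(furan-3-yl)-17-hydroxy-2,6,10,14-tetramethylheptadeca-6,10,14-trien-4-one | C/C(=C\CC/C(C)=C/C[C@H](O)c1ccoc1)CC/C=C(\C)CC(=O)CC(C)C | target

**Step count and risks**
Total step count: 7 (six in the main line plus the preparation of reagent 13). Longest linear sequence: 6 steps (1, 2, 3, 4, 6, 7). Step 3 is expected to be yield-limiting (roughly half) but is a standard oxidation for farnesyl termini.

The three steps most likely to fail:

Step 2 (low conversion with the heteroaryl bromide, β-hydride elimination from the α-boryl alkylpalladium intermediate, or insufficient enantioselectivity). The fallback sets out from 2 and comes back at 7; it makes C1 by acyl-anion alkylation and asymmetric ketone reduction. Furan-3-carbaldehyde and propane-1,3-dithiol (BF3·OEt2, CH2Cl2) give 2-(furan-3-yl)-1,3-dithiane F1. n-Butyllithium (THF, −40 °C) gives [2-(furan-3-yl)-1,3-dithian-2-yl]lithium F2, which is alkylated by 2 to 2-(furan-3-yl)-2-[(2E,6E)-3,7,11-trimethyldodeca-2,6,10-trien-1-yl]-1,3-dithiane F3. MeI and CaCO3 in aqueous MeCN release (3E,7E)-1-(furan-3-yl)-4,8,12-trimethyltrideca-3,7,11-trien-1-one F4. Corey–Bakshi–Shibata reduction with catecholborane and the (R)-2-methyl-oxazaborolidine catalyst (toluene, −78 °C) gives 7, and the route continues with step 3.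

Step 4 (the bromination may not discriminate between the primary allylic and the secondary furyl carbinol). The fallback sets out from 8 and comes back at 17; it carries the terminus forward at the aldehyde level. TEMPO with PhI(OAc)2 (CH2Cl2, rt) oxidises only the primary allylic alcohol of 8 to (2E,6E,10E,13S)-13-(furan-3-yl)-13-hydroxy-2,6,10-trimethyltrideca-2,6,10-trienal F5. F5 is added to 14 (2.2 equiv, generated from 13 as in step 6, THF, −78 °C → rt); the first equivalent forms lithium (1S,3E,7E,11E)-1-(furan-3-yl)-4,8,12-trimethyl-13-oxotrideca-3,7,11-trien-1-olate F6. The second equivalent converts the aldehyde by boron–Wittig olefination into (1S,3E,7E,11E)-1-(furan-3-yl)-4,8,12,16-tetramethyl-14-(4,4,5,5-tetramethyl-1,3,2-dioxaborolan-2-yl)heptadeca-3,7,11,13-tetraen-1-ol F7 (13,14-geometry not controlled and without consequence). H2O2 in NaHCO3-buffered THF liberates the dienol (1S,3E,7E,11E)-1-(furan-3-yl)-4,8,12,16-tetramethylheptadeca-3,7,11,13-tetraene-1,14-diol F8, which ketonises by kinetic protonation at C13 to 17.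

Step 6 (the bulky α,α-diboryl carbanion may act as a base and cause 1,4-elimination of HBr, or the alkoxide may induce deborylation of the bis(boronate)). The fallback sets out from 9 and comes back at 17; it uses a dithiane acyl-anion equivalent. 3-Methylbutanal and propane-1,3-dithiol (BF3·OEt2, CH2Cl2) give 2-(2-methylpropyl)-1,3-dithiane F9. n-Butyllithium (THF, −30 °C) gives [2-(2-methylpropyl)-1,3-dithian-2-yl]lithium F10. Two equivalents of F10 convert 9 into alkoxide 15 and then displace its bromide to give, after aqueous work-up, (1S,3E,7E,11E)-1-(furan-3-yl)-4,8,12-trimethyl-13-[2-(2-methylpropyl)-1,3-dithian-2-yl]trideca-3,7,11-trien-1-ol F11. MeI and CaCO3 in aqueous MeCN (40 °C) hydrolyse the dithiane to the ketone, which is 17.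

**Further compounds**
F1 | step 2 | 2-(furan-3-yl)-1,3-dithiane | C1CSC(SC1)c1ccoc1
F2 | step 2 | [2-(furan-3-yl)-1,3-dithian-2-yl]lithium | [Li]C1(SCCCS1)c1ccoc1
F3 | step 2 | 2-(furan-3-yl)-2-[(2E,6E)-3,7,11-trimethyldodeca-2,6,10-trien-1-yl]-1,3-dithiane | CC(C)=CCC/C(C)=C/CC/C(C)=C/CC1(SCCCS1)c1ccoc1
F4 | step 2 | (3E,7E)-1-(furan-3-yl)-4,8,12-trimethyltrideca-3,7,11-trien-1-one | CC(C)=CCC/C(C)=C/CC/C(C)=C/CC(=O)c1ccoc1
F5 | step 4 | (2E,6E,10E,13S)-13-(furan-3-yl)-13-hydroxy-2,6,10-trimethyltrideca-2,6,10-trienal | O=C/C(C)=C/CC/C(C)=C/CC/C(C)=C/C[C@H](O)c1ccoc1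
F6 | step 4 | lithium (1S,3E,7E,11E)-1-(furan-3-yl)-4,8,12-trimethyl-13-oxotrideca-3,7,11-trien-1-olate | O=C/C(C)=C/CC/C(C)=C/CC/C(C)=C/C[C@H]([O-])c1ccoc1.[Li+]
F7 | step 4 | (1S,3E,7E,11E)-1-(furan-3-yl)-4,8,12,16-tetramethyl-14-(4,4,5,5-tetramethyl-1,3,2-dioxaborolan-2-yl)heptadeca-3,7,11,13-tetraen-1-ol | CC(C)CC(B1OC(C)(C)C(C)(C)O1)=C/C(C)=C/CC/C(C)=C/CC/C(C)=C/C[C@H](O)c1ccoc1
F8 | step 4 | (1S,3E,7E,11E)-1-(furan-3-yl)-4,8,12,16-tetramethylheptadeca-3,7,11,13-tetraene-1,14-diol | CC(C)CC(O)=C/C(C)=C/CC/C(C)=C/CC/C(C)=C/C[C@H](O)c1ccoc1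
F9 | step 6 | 2-(2-methylpropyl)-1,3-dithiane | CC(C)CC1SCCCS1
F10 | step 6 | [2-(2-methylpropyl)-1,3-dithian-2-yl]lithium | [Li]C1(CC(C)C)SCCCS1
F11 | step 6 | (1S,3E,7E,11E)-1-(furan-3-yl)-4,8,12-trimethyl-13-[2-(2-methylpropyl)-1,3-dithian-2-yl]trideca-3,7,11-trien-1-ol | CC(C)CC2(C/C(C)=C/CC/C(C)=C/CC/C(C)=C/C[C@H](O)c1ccoc1)SCCCS2
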